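**Strategy.** Everything rests on cutting the bond between the benzylic CH2 on the resorcylic acid ring and the acetoxy-bearing C-2′ of the tridecyl chain. The key step exploits the oxygen on C-2′: in a hindered benzoate of the C12 primary alcohol this carbon is deprotonated enantioselectively (polarity reversal of a carbinol carbon) and joined to the benzylic carbon, itself a nucleophile as its boronic ester, by a 1,2-shift from boron to carbon; oxidation of the new C–B bond then gives the C-2′ hydroxyl. One operation thus forms the bond and sets C-2′. Precursors: a silyl-protected (S)-11-hydroxydodecyl triisopropylbenzoate and 3,5-bis(benzyloxy)benzyl pinacolboronate; the ring carboxyl is added afterwards.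

Key step: step 5

Remark: the chain is numbered from the benzylic carbon (C-1′) and the SMILES is read as 2′R, 12′S; simple reagents are given with SMILES on the reagent line and carry no number.

**Step 1**
Reactants: 1 9-bromononan-1-ol
Product: 2 9-bromononyl 2,4,6-triisopropylbenzoate
Conditions: 2,4,6-triisopropylbenzoic acid, PPh3, DIAD, THF, 0 °C → rt
Reagents that add atoms: 2,4,6-triisopropylbenzoic acid CC(C)c1cc(C(C)C)c(C(=O)O)c(C(C)C)c1
Why: Mitsunobu esterification, in which the primary hydroxyl is activated as an alkoxyphosphonium ion and displaced by the hindered carboxylate while the alkyl bromide stays untouched.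

**Step 2**
Reactants: 2 9-bromononyl 2,4,6-triisopropylbenzoate; 3 (S)-propylene oxide
Product: 5 (S)-11-hydroxydodecyl 2,4,6-triisopropylbenzoate, via Grignard reagent 4 (not isolated)
Conditions: Mg, THF, rt; then CuI (10 mol %), 3, THF, −30 → 0 °C; sat. aq NH4Cl
Reagents that add atoms: none
Why: Copper-catalysed SN2 opening of a monosubstituted epoxide by a primary alkyl Grignard reagent at the CH2 terminus, which leaves the stereocentre of 3 untouched as the (S)-methyl carbinol; the two ortho isopropyl groups should shield the ester carbonyl from the Grignard carbon.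

**Step 3**
Reactants: 5 (S)-11-hydroxydodecyl 2,4,6-triisopropylbenzoate
Product: 6 (S)-11-[(tert-butyldimethylsilyl)oxy]dodecyl 2,4,6-triisopropylbenzoate
Conditions: TBSCl, imidazole, DMF, rt
Reagents that add atoms: tert-butyldimethylsilyl chloride CC(C)(C)[Si](C)(C)Cl
Why: Standard imidazole-promoted silylation of a secondary alcohol; the TBS ether should tolerate s-BuLi at −78 °C and alkaline peroxide.

**Step 4**
Reactants: 7 3,5-bis(benzyloxy)benzyl bromide
Product: 8 2-[3,5-bis(benzyloxy)benzyl]-4,4,5,5-tetramethyl-1,3,2-dioxaborolane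
Conditions: B2pin2, Pd(dba)2 (3 mol %), P(4-MeOC6H4)3, KOAc, toluene, 50 °C
Reagents that add atoms: bis(pinacolato)diboron CC1(C)OB(OC1(C)C)B1OC(C)(C)C(C)(C)O1
Why: Miyaura borylation of a benzylic halide (oxidative addition of Pd(0) into the benzylic C–Br bond, acetate-assisted transmetalation with the diboron, reductive elimination).

**Step 5**
Reactants: 6 (S)-11-[(tert-butyldimethylsilyl)oxy]dodecyl 2,4,6-triisopropylbenzoate; 8 2-[3,5-bis(benzyloxy)benzyl]-4,4,5,5-tetramethyl-1,3,2-dioxaborolane
Product: 12 (2R,12S)-1-[3,5-bis(benzyloxy)phenyl]-12-[(tert-butyldimethylsilyl)oxy]tridecan-2-ol, via α-lithiated benzoate 9 (not isolated), via lithium boronate complex 10 (not isolated), via secondary pinacol boronic ester 11 (not isolated)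
Conditions: 6 (1.3 equiv), s-BuLi (1.25 equiv), (−)-sparteine (1.3 equiv), Et2O, −78 °C, 5 h; 8 (1.0 equiv), −78 °C, 1 h; then 35 °C, 12 h; then THF, 2 M NaOH, 30% H2O2, 0 °C → rt
Reagents that add atoms: hydrogen peroxide OO
Why: Lithiation–borylation, i.e. a Hoppe-type sparteine-mediated deprotonation followed by a Matteson-type 1,2-metallate rearrangement: s-BuLi/(−)-sparteine should remove the pro-S hydrogen of the O–CH2 group of 6 (directed by the benzoate carbonyl, which its two ortho isopropyl groups protect from addition) to give the configurationally stable carbanion 9, which adds to the boron of 8 with retention to give boronate 10. On warming, the benzylic group migrates from boron to carbon anti to the departing triisopropylbenzoate (inversion), so that the ArCH2–CH bond is formed in 11, and alkaline hydrogen peroxide then replaces boron by hydroxyl with retention. The closest known reaction type is the reagent-controlled homologation of pinacol boronic esters with lithiated primary alkyl triisopropylbenzoates; no ring is closed. The new stereocentre C-2 is controlled by the chiral diamine alone (the silyloxy centre ten carbons away should exert no influence), and the retention–inversion–retention sequence leads to the R configuration because the benzylic arm outranks the alkyl arm. The step needs boron capture to outrun every other reaction of 9 and the benzyl group, not a pinacol oxygen, to migrate; fast ate-complex formation at −78 °C, the good leaving group and the absence of any carbonyl or acidic group in 8 (the ring carboxyl is deliberately held back until step 7, which also rules out lactonisation of the new hydroxyl) should secure this.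

**Step 6**
Reactants: 12 (2R,12S)-1-[3,5-bis(benzyloxy)phenyl]-12-[(tert-butyldimethylsilyl)oxy]tridecan-2-ol
Product: 14 (2R,12S)-1-[3,5-bis(benzyloxy)phenyl]tridecane-2,12-diyl diacetate, via diol 13 (not isolated)
Conditions: TBAF, THF, rt; then Ac2O, Et3N, DMAP, rt
Reagents that add atoms: acetic anhydride CC(=O)OC(C)=O
Why: Fluoride-induced cleavage of the Si–O bond followed in the same flask by DMAP-catalysed acetylation of both secondary hydroxyls; no C–O bond at either stereocentre is broken.

**Step 7**
Reactants: 14 (2R,12S)-1-[3,5-bis(benzyloxy)phenyl]tridecane-2,12-diyl diacetate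
Product: 16 (2R,12S)-1-[3,5-bis(benzyloxy)-2-formylphenyl]tridecane-2,12-diyl diacetate, via aryl iminium chloride 15 (not isolated)
Conditions: POCl3, DMF, 0 → 60 °C; then aq NaOAc, rt
Reagents that add atoms: N,N-dimethylformamide CN(C)C=O; water O
Why: Vilsmeier–Haack formylation, an electrophilic aromatic substitution by the chloroiminium ion that should occur ortho to the side chain and para to a benzyloxy group (the two such positions are equivalent) as in orcinol-type diethers, the position between the two ethers being the more hindered one; acetates and benzyl ethers are inert.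

**Step 8**
Reactants: 16 (2R,12S)-1-[3,5-bis(benzyloxy)-2-formylphenyl]tridecane-2,12-diyl diacetate
Product: 17 2,4-bis(benzyloxy)-6-[(2R,12S)-2,12-diacetoxytridecyl]benzoic acid
Conditions: NaClO2, NaH2PO4, 2-methyl-2-butene, t-BuOH/H2O, rt
Reagents that add atoms: sodium chlorite [Na+].[O-]Cl=O
Why: Pinnick oxidation, in which chlorous acid adds to the aldehyde and fragments to the acid while 2-methyl-2-butene traps hypochlorous acid and so protects the electron-rich ring from chlorination.

**Step 9**
Reactants: 17 2,4-bis(benzyloxy)-6-[(2R,12S)-2,12-diacetoxytridecyl]benzoic acid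
Product: 18 2-[(2R,12S)-2,12-diacetoxytridecyl]-4,6-dihydroxybenzoic acid
Conditions: H2 (1 atm), 10% Pd/C, EtOAc, rt
Reagents that add atoms: none
Why: Catalytic hydrogenolysis of the two aryl benzyl ethers under neutral conditions; the C-2′ acetate is homobenzylic, not benzylic, and both acetates should survive.

**Compound list**
1 | 9-bromononan-1-ol | OCCCCCCCCCBr | starting material
2 | 9-bromononyl 2,4,6-triisopropylbenzoate | CC(C)c1cc(C(C)C)c(C(=O)OCCCCCCCCCBr)c(C(C)C)c1 | intermediate
3 | (S)-propylene oxide | C[C@H]1CO1 | starting material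
4 | 9-(2,4,6-triisopropylbenzoyloxy)nonylmagnesium bromide | CC(C)c1cc(C(C)C)c(C(=O)OCCCCCCCCC[Mg]Br)c(C(C)C)c1 | intermediate (not isolated)
5 | (S)-11-hydroxydodecyl 2,4,6-triisopropylbenzoate | C[C@H](O)CCCCCCCCCCOC(=O)c1c(C(C)C)cc(C(C)C)cc1C(C)C | intermediate
6 | (S)-11-[(tert-butyldimethylsilyl)oxy]dodecyl 2,4,6-triisopropylbenzoate | C[C@H](O[Si](C)(C)C(C)(C)C)CCCCCCCCCCOC(=O)c1c(C(C)C)cc(C(C)C)cc1C(C)C | intermediate
7 | 3,5-bis(benzyloxy)benzyl bromide | BrCc1cc(OCc2ccccc2)cc(OCc2ccccc2)c1 | starting material
8 | 2-[3,5-bis(benzyloxy)benzyl]-4,4,5,5-tetramethyl-1,3,2-dioxaborolane | CC1(C)OB(Cc2cc(OCc3ccccc3)cc(OCc3ccccc3)c2)OC1(C)C | intermediate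
9 | (1S,11S)-11-[(tert-butyldimethylsilyl)oxy]-1-lithiododecyl 2,4,6-triisopropylbenzoate | [Li][C@H](OC(=O)c1c(C(C)C)cc(C(C)C)cc1C(C)C)CCCCCCCCC[C@H](C)O[Si](C)(C)C(C)(C)C | intermediate (not isolated)
10 | lithium boronate complex of 9 and 8 (boron bound to the benzyl group and to the S-configured benzoate-bearing carbon) | [Li+].CC1(C)O[B-](Cc2cc(OCc3ccccc3)cc(OCc3ccccc3)c2)([C@H](OC(=O)c2c(C(C)C)cc(C(C)C)cc2C(C)C)CCCCCCCCC[C@H](C)O[Si](C)(C)C(C)(C)C)OC1(C)C | intermediate (not isolated)
11 | 2-[(2R,12S)-1-[3,5-bis(benzyloxy)phenyl]-12-[(tert-butyldimethylsilyl)oxy]tridecan-2-yl]-4,4,5,5-tetramethyl-1,3,2-dioxaborolane | CC1(C)OB([C@@H](Cc2cc(OCc3ccccc3)cc(OCc3ccccc3)c2)CCCCCCCCC[C@H](C)O[Si](C)(C)C(C)(C)C)OC1(C)C | intermediate (not isolated)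
12 | (2R,12S)-1-[3,5-bis(benzyloxy)phenyl]-12-[(tert-butyldimethylsilyl)oxy]tridecan-2-ol | O[C@H](CCCCCCCCC[C@H](C)O[Si](C)(C)C(C)(C)C)Cc1cc(OCc2ccccc2)cc(OCc2ccccc2)c1 | intermediate
13 | (2R,12S)-1-[3,5-bis(benzyloxy)phenyl]tridecane-2,12-diol | O[C@H](CCCCCCCCC[C@H](C)O)Cc1cc(OCc2ccccc2)cc(OCc2ccccc2)c1 | intermediate (not isolated)
14 | (2R,12S)-1-[3,5-bis(benzyloxy)phenyl]tridecane-2,12-diyl diacetate | CC(=O)O[C@H](CCCCCCCCC[C@H](C)OC(C)=O)Cc1cc(OCc2ccccc2)cc(OCc2ccccc2)c1 | intermediate
15 | N-{2,4-bis(benzyloxy)-6-[(2R,12S)-2,12-diacetoxytridecyl]benzylidene}-N-methylmethanaminium chloride | CC(=O)O[C@H](CCCCCCCCC[C@H](C)OC(C)=O)Cc1cc(OCc2ccccc2)cc(OCc2ccccc2)c1C=[N+](C)C.[Cl-] | intermediate (not isolated)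
16 | (2R,12S)-1-[3,5-bis(benzyloxy)-2-formylphenyl]tridecane-2,12-diyl diacetate | CC(=O)O[C@H](CCCCCCCCC[C@H](C)OC(C)=O)Cc1cc(OCc2ccccc2)cc(OCc2ccccc2)c1C=O | intermediate
17 | 2,4-bis(benzyloxy)-6-[(2R,12S)-2,12-diacetoxytridecyl]benzoic acid | CC(=O)O[C@H](CCCCCCCCC[C@H](C)OC(C)=O)Cc1cc(OCc2ccccc2)cc(OCc2ccccc2)c1C(=O)O | intermediate
18 | 2-[(2R,12S)-2,12-diacetoxytridecyl]-4,6-dihydroxybenzoic acid | CC(=O)O[C@H](CCCCCCCCC[C@H](C)OC(C)=O)Cc1cc(O)cc(O)c1C(=O)O | target

**Total step count:** 9. **Longest linear sequence:** 8 steps (1, 2, 3, 5, 6, 7, 8, 9).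

**Steps most likely to fail**

Step 5. The deprotonation of 6 may be incomplete or insufficiently enantioselective, or the boronate may revert or rearrange sluggishly, so that the coupling stalls or C-2′ is formed with eroded configuration. The fallback sets out from 3 and comes back at 12; it takes the C-2′ stereocentre from a resolved terminal epoxide that is opened by an aryl nucleophile. Dec-9-enylmagnesium bromide F1 (from 10-bromodec-1-ene and Mg) would open 3 under CuI catalysis to give (S)-tridec-12-en-2-ol F2, which would be silylated (TBSCl, imidazole) to (S)-tert-butyldimethyl(tridec-12-en-2-yloxy)silane F3. mCPBA would give the epoxide (S)-tert-butyldimethyl{[11-(oxiran-2-yl)undecan-2-yl]oxy}silane F4 as a mixture of both epimers at the oxirane carbon. Hydrolytic kinetic resolution with the enantiomer of the (salen)Co(III) acetate catalyst that hydrolyses the unwanted epimer should leave the (R)-oxirane, (S)-tert-butyldimethyl{[11-((R)-oxiran-2-yl)undecan-2-yl]oxy}silane F5. CuI-catalysed opening of F5 at its CH2 terminus with 3,5-bis(benzyloxy)phenylmagnesium bromide F6 (from 1,3-bis(benzyloxy)-5-bromobenzene and Mg) would then deliver 12.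

Step 7. The bulky chloroiminium electrophile may react slowly at the ring position flanked by the branched side chain or attack the position between the two benzyloxy groups, and prolonged heating may begin to cleave acetates. The fallback sets out from 14 and comes back at 18; it replaces formylation and oxidation by halogenation and carbonylation. NBS in MeCN at 0 °C should brominate ortho to the chain and para to a benzyloxy group to give (2R,12S)-1-[3,5-bis(benzyloxy)-2-bromophenyl]tridecane-2,12-diyl diacetate F7. Palladium-catalysed alkoxycarbonylation (Pd(OAc)2, Xantphos, CO, BnOH, Et3N, toluene, 100 °C) would give benzyl 2,4-bis(benzyloxy)-6-[(2R,12S)-2,12-diacetoxytridecyl]benzoate F8, and hydrogenolysis under the conditions of step 9 would remove all three benzyl groups to give 18, so that step 8 is no longer needed.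

Step 2. Magnesium insertion into 2 may be accompanied by Wurtz homocoupling or by attack of the organomagnesium carbon on the ester, and the epoxide may be diverted to a halohydrin. The fallback sets out from 1 and comes back at 5; it carries the hydroxyl through the Grignard stage as its magnesium alkoxide and introduces the hindered ester afterwards. Compound 1 would be deprotonated with i-PrMgCl and then treated with magnesium to give the alkoxide Grignard reagent 9-(chloromagnesiooxy)nonylmagnesium bromide F9, whose CuI-catalysed reaction with 3 should give (S)-dodecane-1,11-diol F10. Mitsunobu esterification with one equivalent of 2,4,6-triisopropylbenzoic acid, which should select the primary hydroxyl, would lead to 5.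

**Further compounds**
F1 | step 5 | dec-9-enylmagnesium bromide | C=CCCCCCCCC[Mg]Br
F2 | step 5 | (S)-tridec-12-en-2-ol | C[C@H](O)CCCCCCCCCC=C
F3 | step 5 | (S)-tert-butyldimethyl(tridec-12-en-2-yloxy)silane | C[C@H](O[Si](C)(C)C(C)(C)C)CCCCCCCCCC=C
F4 | step 5 | (S)-tert-butyldimethyl{[11-(oxiran-2-yl)undecan-2-yl]oxy}silane, both epimers at the oxirane carbon | C[C@H](O[Si](C)(C)C(C)(C)C)CCCCCCCCCC1CO1
F5 | step 5 | (S)-tert-butyldimethyl{[11-((R)-oxiran-2-yl)undecan-2-yl]oxy}silane | C[C@H](O[Si](C)(C)C(C)(C)C)CCCCCCCCC[C@@H]1CO1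
F6 | step 5 | 3,5-bis(benzyloxy)phenylmagnesium bromide | Br[Mg]c1cc(OCc2ccccc2)cc(OCc2ccccc2)c1
F7 | step 7 | (2R,12S)-1-[3,5-bis(benzyloxy)-2-bromophenyl]tridecane-2,12-diyl diacetate | CC(=O)O[C@H](CCCCCCCCC[C@H](C)OC(C)=O)Cc1cc(OCc2ccccc2)cc(OCc2ccccc2)c1Br
F8 | step 7 | benzyl 2,4-bis(benzyloxy)-6-[(2R,12S)-2,12-diacetoxytridecyl]benzoate | CC(=O)O[C@H](CCCCCCCCC[C@H](C)OC(C)=O)Cc1cc(OCc2ccccc2)cc(OCc2ccccc2)c1C(=O)OCc1ccccc1
F9 | step 2 | 9-(chloromagnesiooxy)nonylmagnesium bromide | Cl[Mg]OCCCCCCCCC[Mg]Br
F10 | step 2 | (S)-dodecane-1,11-diol | C[C@H](O)CCCCCCCCCCO
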